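The cyclohexane is disconnected across the C3–C4 and C5–C6 ring bonds (target numbering: C1 CBrMe, C2 CH–chlorovinyl, C4 CHBr, C5 CClMe) into isoprene and (E)-4-chloropent-3-en-2-one. A catalytic enantioselective Diels–Alder reaction joins them and creates, in one operation, the quaternary C5 and C4, the E geometry fixing acetyl trans to chlorine. It exploits the vicinal C4/C5 pair and the para relationship of C4 to the methyl-bearing C1. The acetyl group then becomes an acetoxy group that steers a formaldehyde ene reaction at C2. Takai olefination, radical hydrobromination at C1 and inversion of the C4 alcohol to the bromide complete the synthesis.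

Key step: step 2

Assumption 1: enone 2 is taken as the E isomer (chlorine anti to acetyl), expected to be favoured after HCl equilibration and separable from the Z isomer by distillation.
Assumption 2: the enantiomer of the oxazaborolidinium ion is chosen to direct isoprene to the enone face that gives (1S,6R)-4.

Step 1
Reactants: 1 pentane-2,4-dione
Product: 2 (E)-4-chloropent-3-en-2-one
Conditions: (COCl)2 (1.1 equiv), DMF (cat.), CH2Cl2, 0 → 25 °C; fractional distillation
Reagents that add atoms: oxalyl chloride, ClC(=O)C(Cl)=O
Why: Activation of the enol of the 1,3-diketone by oxalyl chloride and addition–elimination by chloride (β-chloro enone synthesis from a β-diketone) should give the vinylogous acid chloride; no stereocentre is formed.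

Step 2
Reactants: 2 (E)-4-chloropent-3-en-2-one; 3 isoprene (2-methylbuta-1,3-diene)
Product: 4 1-[(1S,6R)-6-chloro-4,6-dimethylcyclohex-3-en-1-yl]ethan-1-one
Conditions: 3,3-diphenyl-1-(2-methylphenyl)tetrahydro-1H,3H-pyrrolo[1,2-c][1,3,2]oxazaborole (20 mol %, enantiomer chosen for the required enone face), Tf2NH (20 mol %), isoprene (5 equiv), CH2Cl2, −20 → 0 °C; non-basic work-up
Reagents that add atoms: none
Why: The oxazaborolidinium ion binds the acetyl oxygen of 2 and lowers the enone LUMO, so that isoprene should add in a concerted, asynchronous normal-electron-demand Diels–Alder reaction; the closest known reaction type is the chiral cationic oxazaborolidine-catalysed Diels–Alder reaction of acyclic α,β-unsaturated ketones with simple dienes. The cyclohexene ring is closed by an intermolecular suprafacial [4+2] cycloaddition in which the C1–C2 and C5–C6 bonds of 4 form in the same step. The relative configuration of the new quaternary C6 (methyl, chlorine) and of C1 follows stereospecifically from the E geometry of 2, which places acetyl cis to methyl and trans to chlorine, while the absolute configuration (1S,6R) is set by the catalyst, which shields one face of the bound enone. The step needs para regioselectivity, secured by the 2-methyl group of isoprene (largest HOMO coefficient at its C1, which bonds to the β-carbon of the enone), and it needs cycloaddition to outrun Lewis-acid-assisted loss of chloride, which the weakly nucleophilic diene and the low temperature favour. Endo and exo approach give the same product because the diene termini are unsubstituted.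

Step 3
Reactants: 4 1-[(1S,6R)-6-chloro-4,6-dimethylcyclohex-3-en-1-yl]ethan-1-one
Product: 5 (1R,6R)-6-chloro-4,6-dimethylcyclohex-3-en-1-yl acetate
Conditions: Me3SiOOSiMe3 (2 equiv), SnCl4 (0.3 equiv), trans-cyclohexane-1,2-diamine (0.3 equiv), 4 Å molecular sieves, CH2Cl2, 25 °C
Reagents that add atoms: bis(trimethylsilyl) peroxide, C[Si](C)(C)OO[Si](C)(C)C
Why: In this Baeyer–Villiger oxidation the secondary ring carbon migrates in preference to methyl and with retention, so C1 keeps its oxygen trans to chlorine, and the silyl peroxide should leave the trisubstituted alkene untouched while removing the β-chloro ketone motif that is prone to loss of HCl.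

Step 4
Reactants: 5 (1R,6R)-6-chloro-4,6-dimethylcyclohex-3-en-1-yl acetate
Product: 6 (1R,2R,5R)-2-chloro-5-(hydroxymethyl)-2-methyl-4-methylidenecyclohexyl acetate
Conditions: (CH2O)n (3 equiv), Me2AlCl (2.5 equiv), CH2Cl2, −78 → 0 °C
Reagents that add atoms: formaldehyde (from paraformaldehyde), C=O
Why: In this Lewis-acid-promoted carbonyl-ene reaction formaldehyde should bond to the alkene CH carbon (C5 of 6) with transfer of a methyl hydrogen to give the exocyclic alkene; C–C bond formation by axial attack on the half-chair that keeps the acetoxy group equatorial occurs on the face anti to that group and sets C5 (R), and any isomer with the alkene in the ring converges to the same tertiary bromide in step 7.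

Step 5
Reactants: 6 (1R,2R,5R)-2-chloro-5-(hydroxymethyl)-2-methyl-4-methylidenecyclohexyl acetate
Product: 7 (1R,2R,5R)-2-chloro-5-formyl-2-methyl-4-methylidenecyclohexyl acetate
Conditions: Dess–Martin periodinane (1.3 equiv), CH2Cl2, 0 °C; aqueous NaHCO3/Na2S2O3 work-up; crude aldehyde used at once
Reagents that add atoms: none
Why: Dess–Martin oxidation of the primary alcohol under near-neutral conditions should give the β,γ-unsaturated aldehyde without touching the acetate, the alkene or the C5 stereocentre, provided the aldehyde is not stored.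

Step 6
Reactants: 7 (1R,2R,5R)-2-chloro-5-formyl-2-methyl-4-methylidenecyclohexyl acetate
Product: 8 (1R,2R,5S)-2-chloro-5-[(E)-2-chloroethenyl]-2-methyl-4-methylidenecyclohexyl acetate
Conditions: CrCl2 (6 equiv), CHCl3 (2 equiv), THF, 65 °C
Reagents that add atoms: chloroform, ClC(Cl)Cl
Why: In the Takai–Utimoto olefination the geminal dichromium species formed from chloroform adds to the aldehyde and eliminates to give the E vinyl chloride; the non-basic medium should leave C5 and the acetate intact.

Step 7
Reactants: 8 (1R,2R,5S)-2-chloro-5-[(E)-2-chloroethenyl]-2-methyl-4-methylidenecyclohexyl acetate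
Product: 9 (1R,2R,4R,5S)-4-bromo-2-chloro-5-[(E)-2-chloroethenyl]-2,4-dimethylcyclohexyl acetate
Conditions: Co(acac)2 (0.25 equiv), t-BuOOH (0.25 equiv), PhSiH3 (2 equiv), TsBr (2.5 equiv), n-PrOH, 23 °C
Reagents that add atoms: 4-methylbenzenesulfonyl bromide, Cc1ccc(cc1)S(=O)(=O)Br
Why: In this Markovnikov hydrobromination by metal-hydride hydrogen atom transfer the cobalt hydride delivers H to the terminal CH2 and the tertiary C4 radical abstracts bromine from TsBr; in the chair with the chlorovinyl group equatorial the axial C2–Cl bond blocks the axial face of C4, so bromine should enter equatorially (4R), and the 1,2-disubstituted vinyl chloride reacts far more slowly.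

Step 8
Reactants: 9 (1R,2R,4R,5S)-4-bromo-2-chloro-5-[(E)-2-chloroethenyl]-2,4-dimethylcyclohexyl acetate
Product: 10 (1R,2R,4R,5S)-4-bromo-2-chloro-5-[(E)-2-chloroethenyl]-2,4-dimethylcyclohexan-1-ol
Conditions: i-Bu2AlH (2.5 equiv), CH2Cl2, −78 °C; potassium sodium tartrate work-up at 0 °C
Reagents that add atoms: none
Why: Reductive cleavage of the acetate at low temperature should free the secondary alcohol without a basic alkoxide that could close an epoxide onto the tertiary chloride; no stereocentre is touched.

Step 9
Reactants: 10 (1R,2R,4R,5S)-4-bromo-2-chloro-5-[(E)-2-chloroethenyl]-2,4-dimethylcyclohexan-1-ol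
Product: 11 (1R,2S,4S,5R)-1,4-dibromo-5-chloro-2-[(E)-2-chloroethenyl]-1,5-dimethylcyclohexane
Conditions: Ph3P (2 equiv), CBr4 (2 equiv), CH2Cl2, 0 → 25 °C
Reagents that add atoms: carbon tetrabromide, BrC(Br)(Br)Br
Why: In the Appel reaction bromide displaces the alkoxyphosphonium ion by SN2 with inversion, turning the axial alcohol trans to chlorine into the equatorial bromide cis to chlorine, as in the preparation of cis-1,2-dihalocyclohexanes from trans-2-halocyclohexanols with halophosphonium reagents.

Compound list
1 | pentane-2,4-dione | CC(=O)CC(C)=O | starting material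
2 | (E)-4-chloropent-3-en-2-one | C/C(Cl)=C\C(C)=O | intermediate
3 | isoprene (2-methylbuta-1,3-diene) | C=CC(C)=C | starting material
4 | 1-[(1S,6R)-6-chloro-4,6-dimethylcyclohex-3-en-1-yl]ethan-1-one | C[C@@]1(Cl)CC(C)=CC[C@H]1C(C)=O | intermediate
5 | (1R,6R)-6-chloro-4,6-dimethylcyclohex-3-en-1-yl acetate | C[C@@]1(Cl)CC(C)=CC[C@H]1OC(C)=O | intermediate
6 | (1R,2R,5R)-2-chloro-5-(hydroxymethyl)-2-methyl-4-methylidenecyclohexyl acetate | C[C@@]1(Cl)CC(=C)[C@H](CO)C[C@H]1OC(C)=O | intermediate
7 | (1R,2R,5R)-2-chloro-5-formyl-2-methyl-4-methylidenecyclohexyl acetate | C[C@@]1(Cl)CC(=C)[C@H](C=O)C[C@H]1OC(C)=O | intermediate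
8 | (1R,2R,5S)-2-chloro-5-[(E)-2-chloroethenyl]-2-methyl-4-methylidenecyclohexyl acetate | C[C@@]1(Cl)CC(=C)[C@H](/C=C/Cl)C[C@H]1OC(C)=O | intermediate
9 | (1R,2R,4R,5S)-4-bromo-2-chloro-5-[(E)-2-chloroethenyl]-2,4-dimethylcyclohexyl acetate | C[C@@]1(Cl)C[C@@](C)(Br)[C@H](/C=C/Cl)C[C@H]1OC(C)=O | intermediate
10 | (1R,2R,4R,5S)-4-bromo-2-chloro-5-[(E)-2-chloroethenyl]-2,4-dimethylcyclohexan-1-ol | C[C@@]1(Cl)C[C@@](C)(Br)[C@H](/C=C/Cl)C[C@H]1O | intermediate
11 | (1R,2S,4S,5R)-1,4-dibromo-5-chloro-2-[(E)-2-chloroethenyl]-1,5-dimethylcyclohexane | C[C@@]1(Cl)C[C@@](C)(Br)[C@H](/C=C/Cl)C[C@@H]1Br | target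

Total step count: 9
Longest linear sequence: 9 steps (1 → 11)

Steps most likely to fail

Step 2 (key cycloaddition). The β,β-disubstituted enone may react too slowly, the Lewis acid may promote ionisation or addition–elimination at the C–Cl carbon, and facial discrimination by the catalyst may be insufficient. The fallback replaces catalyst control by auxiliary control; it sets out from isoprene 3 and comes back at ketone 4. (E)-3-Chlorobut-2-enoic acid is coupled with (R)-4-benzyl-1,3-oxazolidin-2-one (DCC, DMAP, CH2Cl2) to give (4R)-4-benzyl-3-[(E)-3-chlorobut-2-enoyl]-1,3-oxazolidin-2-one F1. With Et2AlCl (1.4 equiv) in CH2Cl2 at −30 °C, 3 should add to the chelated s-cis imide on the face opposite the benzyl group to give (4R)-4-benzyl-3-[(1S,6R)-6-chloro-4,6-dimethylcyclohex-3-ene-1-carbonyl]-1,3-oxazolidin-2-one F2. AlMe3 and MeNH(OMe)·HCl release the auxiliary and give (1S,6R)-6-chloro-N-methoxy-N,4,6-trimethylcyclohex-3-ene-1-carboxamide F3, and MeMgBr in THF at −20 °C gives 4.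

Step 4 (ene reaction). The aluminium Lewis acid may ionise the tertiary chloride, hydrogen may be transferred from the ring CH2 as well as from the methyl group, and facial selectivity at C5 may be poor. The fallback replaces the ene reaction by electrophilic substitution of an allylsilane; it sets out from enone 2 and comes back at aldehyde 7. Trimethyl(2-methylidenebut-3-en-1-yl)silane F4 (from chloroprene and Me3SiCH2MgCl with NiCl2(dppp)) is used in place of isoprene in the cycloaddition of step 2 to give 1-[(1S,6R)-6-chloro-6-methyl-4-[(trimethylsilyl)methyl]cyclohex-3-en-1-yl]ethan-1-one F5. Baeyer–Villiger oxidation as in step 3 gives (1R,6R)-6-chloro-6-methyl-4-[(trimethylsilyl)methyl]cyclohex-3-en-1-yl acetate F6. A Hosomi–Sakurai reaction with HC(OMe)3 and TMSOTf (cat.) in CH2Cl2 at −78 °C should give (1R,2R,5R)-2-chloro-5-(dimethoxymethyl)-2-methyl-4-methylidenecyclohexyl acetate F7, with the exocyclic alkene fixed by loss of silicon. Wet oxalic acid on silica then gives 7.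

Step 9 (bromide displacement). At the hindered carbon next to the quaternary centre, β-elimination from the alkoxyphosphonium ion or participation of the anti-periplanar chlorine (retention or chlorine migration) may outrun direct displacement. The fallback replaces substitution at carbon by hydrogen delivery to carbon; it sets out from alcohol 10 and comes back at target 11. Dess–Martin oxidation gives (2R,4R,5S)-4-bromo-2-chloro-5-[(E)-2-chloroethenyl]-2,4-dimethylcyclohexan-1-one F8. (PhO)3P, Br2 and Et3N in CH2Cl2 (−60 → 40 °C) convert the ketone into (3R,4R,6R)-1,4-dibromo-6-chloro-3-[(E)-2-chloroethenyl]-4,6-dimethylcyclohex-1-ene F9. Hydrogen-atom-transfer hydrogenation (Mn(dpm)3 cat., PhSiH3, t-BuOOH, i-PrOH, 23 °C) should reduce the trisubstituted bromoalkene faster than the 1,2-disubstituted chloroalkene and deliver hydrogen to the α-bromo radical axially, anti to the axial C–Cl bond, leaving bromine equatorial and cis to chlorine in 11.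

Further compounds
F1 | step 2 | (4R)-4-benzyl-3-[(E)-3-chlorobut-2-enoyl]-1,3-oxazolidin-2-one | C/C(Cl)=C\C(=O)N1[C@H](Cc2ccccc2)COC1=O
F2 | step 2 | (4R)-4-benzyl-3-[(1S,6R)-6-chloro-4,6-dimethylcyclohex-3-ene-1-carbonyl]-1,3-oxazolidin-2-one | C[C@@]1(Cl)CC(C)=CC[C@H]1C(=O)N2[C@H](Cc3ccccc3)COC2=O
F3 | step 2 | (1S,6R)-6-chloro-N-methoxy-N,4,6-trimethylcyclohex-3-ene-1-carboxamide | C[C@@]1(Cl)CC(C)=CC[C@H]1C(=O)N(C)OC
F4 | step 4 | trimethyl(2-methylidenebut-3-en-1-yl)silane | C=CC(=C)C[Si](C)(C)C
F5 | step 4 | 1-[(1S,6R)-6-chloro-6-methyl-4-[(trimethylsilyl)methyl]cyclohex-3-en-1-yl]ethan-1-one | C[C@@]1(Cl)CC(C[Si](C)(C)C)=CC[C@H]1C(C)=O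
F6 | step 4 | (1R,6R)-6-chloro-6-methyl-4-[(trimethylsilyl)methyl]cyclohex-3-en-1-yl acetate | C[C@@]1(Cl)CC(C[Si](C)(C)C)=CC[C@H]1OC(C)=O
F7 | step 4 | (1R,2R,5R)-2-chloro-5-(dimethoxymethyl)-2-methyl-4-methylidenecyclohexyl acetate | C[C@@]1(Cl)CC(=C)[C@H](C(OC)OC)C[C@H]1OC(C)=O
F8 | step 9 | (2R,4R,5S)-4-bromo-2-chloro-5-[(E)-2-chloroethenyl]-2,4-dimethylcyclohexan-1-one | C[C@@]1(Cl)C[C@@](C)(Br)[C@H](/C=C/Cl)CC1=O
F9 | step 9 | (3R,4R,6R)-1,4-dibromo-6-chloro-3-[(E)-2-chloroethenyl]-4,6-dimethylcyclohex-1-ene | C[C@@]1(Cl)C[C@@](C)(Br)[C@H](/C=C/Cl)C=C1Br
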